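The 2,2‑dimethylchroman ring is cut across C4–C3 and O1–C2: an o‑quinone methide of a phloroglucinol unit adds isobutene in an inverse‑demand hetero‑Diels–Alder reaction. The feature exploited is that chroman C4a is flanked by C8a–O1 and by C5, the carbon that carries benzofuran C2. Treating C5 as a latent phenol makes the precursor, a 2‑(aminomethyl)resorcinol, mirror‑symmetric, so either hydroxyl closes to the same chroman and the other becomes the triflate for the biaryl bond. One operation thus builds the pyran ring from a Mannich base and a C4 gas. Both aromatic halves come from one silylated 2,4,6‑trihydroxybenzaldehyde; the side‑chain stereocentre is set by Cu–H hydroboration and Zweifel olefination.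

Key step: step 3

Remarks on the chemistry (assumptions):
- The target stereocentre is (R) (aryl > isopropenyl > methyl > H).
- The ligand antipode in step 12 is the one that gives the (S)‑boronate. This is expected to be (R)‑DTBM‑SEGPHOS by analogy with styrene; if the opposite sense is found, the mirror‑image ligand is used.
- Compounds 1, 2, 4, 6, 9, 14, 16, 18, 22, 24, 26 and 28 are taken as commercial.
- Chroman numbering (O1, C2 … C8a) is used for the pyran‑fused half and benzofuran numbering for the other half.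

Step 1
Reactants: 1 2,4,6‑trihydroxybenzaldehyde; 2 chlorotriisopropylsilane
Product: 3 2,6‑dihydroxy‑4‑(triisopropylsilyloxy)benzaldehyde
Conditions: TIPSCl (1.05 equiv), imidazole, DMF, 0 °C
Reagents that add atoms: chlorotriisopropylsilane, CC(C)[Si](Cl)(C(C)C)C(C)C
Why: Regioselective O‑silylation: the 4‑OH is the most acidic hydroxyl and the only one neither chelated to nor crowded by the formyl group, so one equivalent of the bulky silyl chloride should mark it alone and leave a symmetric 2,6‑diol.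

Step 2
Reactants: 3 2,6‑dihydroxy‑4‑(triisopropylsilyloxy)benzaldehyde; 4 dimethylamine
Product: 5 2‑[(dimethylamino)methyl]‑5‑(triisopropylsilyloxy)benzene‑1,3‑diol
Conditions: Me2NH (2 M in THF), NaBH(OAc)3, AcOH (cat.), DCE, rt
Reagents that add atoms: dimethylamine, CNC
Why: Reductive amination of the salicylaldehyde through its iminium form should give the phenolic Mannich base without touching the aryl silyl ether.

Step 3
Reactants: 5 2‑[(dimethylamino)methyl]‑5‑(triisopropylsilyloxy)benzene‑1,3‑diol; 6 isobutene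
Product: 8 2,2‑dimethyl‑7‑(triisopropylsilyloxy)chroman‑5‑ol, via o‑quinone methide 7 (not isolated)
Conditions: isobutene (condensed, ca. 20 equiv), toluene (0.02 M), sealed tube, 140 °C
Reagents that add atoms: isobutene, C=C(C)C
Why: Heating the Mannich base expels dimethylamine (retro‑Mannich/E1cB through the H‑bonded phenol) to give o‑quinone methide 7, whose oxa‑diene (exocyclic C=C–C=O) undergoes an inverse‑electron‑demand hetero‑Diels–Alder reaction with isobutene; bond formation is asynchronous, the electrophilic methylene attacking the CH2 terminus (C4–C3) while positive charge builds at the tertiary carbon that the oxygen captures (O1–C2). The closest known reaction type is the thermal o‑quinone methide/alkene [4+2] of phenolic Mannich bases or phenol–formaldehyde mixtures with 1,1‑disubstituted alkenes, which gives 2,2‑disubstituted chromans. The dihydropyran ring closes by a suprafacial [4+2] cycloaddition (six‑membered ring, rearomatising the arene), and no stereocentre is formed. Regiochemistry (2,2‑ not 3,3‑dimethyl) follows from the polarity match, and the choice of ring oxygen needs no control because the two hydroxyls flanking the methylene are equivalent by symmetry. Cycloaddition should be favoured over C‑alkylation of a second arene by the large excess of isobutene, the high dilution of 5 and the TIPS group that shields both free ring positions, while the absence of acid prevents tert‑butylation by isobutene.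

Step 4
Reactants: 8 2,2‑dimethyl‑7‑(triisopropylsilyloxy)chroman‑5‑ol; 9 3‑chloro‑3‑methylbut‑1‑yne
Product: 10 2,2‑dimethyl‑5‑(2‑methylbut‑3‑yn‑2‑yloxy)‑7‑(triisopropylsilyloxy)chroman
Conditions: DBU, CuCl2·2H2O (1 mol %), MeCN, 0 °C to rt
Reagents that add atoms: 3‑chloro‑3‑methylbut‑1‑yne, C#CC(C)(C)Cl
Why: Copper‑catalysed propargylic etherification of the single free phenol (via a copper acetylide/allenylidene) should install the tertiary ether without C‑alkylation.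

Step 5
Reactants: 10 2,2‑dimethyl‑5‑(2‑methylbut‑3‑yn‑2‑yloxy)‑7‑(triisopropylsilyloxy)chroman
Product: 11 2,2‑dimethyl‑5‑(2‑methylbut‑3‑en‑2‑yloxy)‑7‑(triisopropylsilyloxy)chroman
Conditions: H2 (1 atm), Lindlar catalyst, quinoline, EtOAc, rt
Reagents that add atoms: none
Why: Lindlar semi‑hydrogenation stops the terminal alkyne at the alkene and leaves aryl and silyl ethers alone.

Step 6
Reactants: 11 2,2‑dimethyl‑5‑(2‑methylbut‑3‑en‑2‑yloxy)‑7‑(triisopropylsilyloxy)chroman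
Product: 13 2,2‑dimethyl‑6‑(3‑methylbut‑2‑enyl)‑7‑(triisopropylsilyloxy)chroman‑5‑ol, via ortho‑dienone 12 (not isolated)
Conditions: N,N‑diethylaniline, 140 °C
Reagents that add atoms: none
Why: Aromatic Claisen [3,3] rearrangement of the 1,1‑dimethylallyl ether transfers the allyl unit with inversion to C6, the only unsubstituted ortho carbon (C4a is blocked), and enolisation of dienone 12 restores the phenol.

Step 7
Reactants: 13 2,2‑dimethyl‑6‑(3‑methylbut‑2‑enyl)‑7‑(triisopropylsilyloxy)chroman‑5‑ol; 14 N‑phenylbis(trifluoromethanesulfonimide)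
Product: 15 2,2‑dimethyl‑6‑(3‑methylbut‑2‑enyl)‑7‑(triisopropylsilyloxy)chroman‑5‑yl trifluoromethanesulfonate
Conditions: KHMDS, PhNTf2, THF, −78 °C to rt
Reagents that add atoms: N‑phenylbis(trifluoromethanesulfonimide), O=S(=O)(N(c1ccccc1)S(=O)(=O)C(F)(F)F)C(F)(F)F
Why: O‑triflation of the potassium phenoxide with a neutral triflyl donor avoids the acid that would cyclise the ortho‑prenyl phenol.

Step 8
Reactants: 3 2,6‑dihydroxy‑4‑(triisopropylsilyloxy)benzaldehyde; 16 N‑iodosuccinimide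
Product: 17 2,6‑dihydroxy‑3‑iodo‑4‑(triisopropylsilyloxy)benzaldehyde
Conditions: NIS (1.0 equiv), MeCN, −20 to 0 °C, dark
Reagents that add atoms: N‑iodosuccinimide, O=C1CCC(=O)N1I
Why: Electrophilic aromatic iodination; C3 and C5 of 3 are equivalent by symmetry, so mono‑iodination with one equivalent of NIS can give only one isomer.

Step 9
Reactants: 17 2,6‑dihydroxy‑3‑iodo‑4‑(triisopropylsilyloxy)benzaldehyde; 18 ethynyltrimethylsilane
Product: 21 4,6‑dihydroxybenzofuran‑7‑carbaldehyde, via alkynylphenol 19 (not isolated), via 2‑silylbenzofuran 20 (not isolated)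
Conditions: Pd(PPh3)2Cl2 (5 mol %), CuI (10 mol %), Et3N, DMF, 70 °C; then TBAF (4 equiv), THF, rt
Reagents that add atoms: ethynyltrimethylsilane, C#C[Si](C)(C)C
Why: Sonogashira coupling followed by copper/palladium‑assisted 5‑endo‑dig heteroannulation can use only the 2‑OH because the 4‑O is silylated, which fixes the furan fusion, after which fluoride strips the C2‑silyl group and the silyl ether.

Step 10
Reactants: 21 4,6‑dihydroxybenzofuran‑7‑carbaldehyde; 22 triisopropylsilyl trifluoromethanesulfonate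
Product: 23 4,6‑bis(triisopropylsilyloxy)benzofuran‑7‑carbaldehyde
Conditions: TIPSOTf (2.5 equiv), 2,6‑lutidine, CH2Cl2, 0 °C to rt
Reagents that add atoms: triisopropylsilyl trifluoromethanesulfonate, CC(C)[Si](OS(=O)(=O)C(F)(F)F)(C(C)C)C(C)C
Why: A silyl triflate with a hindered base should silylate both phenols, including the formyl‑chelated 6‑OH.

Step 11
Reactants: 23 4,6‑bis(triisopropylsilyloxy)benzofuran‑7‑carbaldehyde; 24 methyltriphenylphosphonium bromide
Product: 25 7‑ethenyl‑4,6‑bis(triisopropylsilyloxy)benzofuran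
Conditions: Ph3PCH3Br, KOtBu, THF, 0 °C to rt
Reagents that add atoms: methyltriphenylphosphonium bromide, C[P+](c1ccccc1)(c1ccccc1)c1ccccc1.[Br-]
Why: Wittig methylenation with the small unstabilised ylide tolerates the flanked, electron‑rich aldehyde.

Step 12
Reactants: 25 7‑ethenyl‑4,6‑bis(triisopropylsilyloxy)benzofuran; 26 pinacolborane
Product: 27 2‑[(1S)‑1‑[4,6‑bis(triisopropylsilyloxy)benzofuran‑7‑yl]ethyl]‑4,4,5,5‑tetramethyl‑1,3,2‑dioxaborolane
Conditions: CuCl (5 mol %), (R)‑DTBM‑SEGPHOS (6 mol %), NaOtBu (10 mol %), HBpin, toluene, rt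
Reagents that add atoms: pinacolborane, CC1(C)OBOC1(C)C
Why: Copper hydride‑catalysed Markovnikov hydroboration of a vinylarene: the chiral bisphosphine controls the face of hydrocupration (Cu to the benzylic carbon) and stereoretentive σ‑bond metathesis with pinacolborane should deliver the (S)‑boronate.

Step 13
Reactants: 27 2‑[(1S)‑1‑[4,6‑bis(triisopropylsilyloxy)benzofuran‑7‑yl]ethyl]‑4,4,5,5‑tetramethyl‑1,3,2‑dioxaborolane; 28 2‑bromopropene
Product: 31 7‑[(2R)‑3‑methylbut‑3‑en‑2‑yl]‑4,6‑bis(triisopropylsilyloxy)benzofuran, via boronate complex 29 (not isolated), via iodoalkyl boronate 30 (not isolated)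
Conditions: 2‑bromopropene, t‑BuLi (2 equiv per bromide), Et2O/THF, −78 °C; add 27; I2, THF/MeOH, −78 °C; NaOMe, MeOH, −78 °C to rt
Reagents that add atoms: 2‑bromopropene, C=C(C)Br (used as isopropenyllithium, [Li]C(C)=C)
Why: Zweifel olefination: boronate complex 29 undergoes iodine‑triggered 1,2‑migration of the benzylic carbon with retention of configuration and methoxide‑induced anti‑elimination of boron and iodide, so the (S)‑boronate gives the (R)‑alkene (same spatial arrangement, changed CIP priorities).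

Step 14
Reactants: 31 7‑[(2R)‑3‑methylbut‑3‑en‑2‑yl]‑4,6‑bis(triisopropylsilyloxy)benzofuran; 15 2,2‑dimethyl‑6‑(3‑methylbut‑2‑enyl)‑7‑(triisopropylsilyloxy)chroman‑5‑yl trifluoromethanesulfonate
Product: 34 2‑[2,2‑dimethyl‑6‑(3‑methylbut‑2‑enyl)‑7‑(triisopropylsilyloxy)chroman‑5‑yl]‑7‑[(2R)‑3‑methylbut‑3‑en‑2‑yl]‑4,6‑bis(triisopropylsilyloxy)benzofuran, via 2‑lithiobenzofuran 32 (not isolated), via 2‑benzofuranylzinc chloride 33 (not isolated)
Conditions: n‑BuLi (1.1 equiv), THF, −78 °C; ZnCl2, −78 °C to rt; 15, Pd2(dba)3 (2.5 mol %), XPhos (10 mol %), THF, 65 °C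
Reagents that add atoms: none
Why: Negishi cross‑coupling: selective C2‑lithiation of the benzofuran, transmetalation to zinc and Pd/XPhos‑catalysed coupling, a catalyst system made for di‑ortho‑substituted electrophiles, should join the halves without touching the benzylic stereocentre.

Step 15
Reactants: 34 2‑[2,2‑dimethyl‑6‑(3‑methylbut‑2‑enyl)‑7‑(triisopropylsilyloxy)chroman‑5‑yl]‑7‑[(2R)‑3‑methylbut‑3‑en‑2‑yl]‑4,6‑bis(triisopropylsilyloxy)benzofuran
Product: 35 2‑[7‑hydroxy‑2,2‑dimethyl‑6‑(3‑methylbut‑2‑enyl)chroman‑5‑yl]‑7‑[(2R)‑3‑methylbut‑3‑en‑2‑yl]benzofuran‑4,6‑diol (CNP0325834.1)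
Conditions: TBAF (3.6 equiv), AcOH (3.6 equiv), THF, 0 °C to rt, under argon
Reagents that add atoms: none
Why: Fluoride‑mediated cleavage of the three aryl silyl ethers under buffered, non‑acidic conditions should leave the prenyl and isopropenyl groups and the stereocentre unchanged.

Compound list
1 | 2,4,6‑trihydroxybenzaldehyde | O=Cc1c(O)cc(O)cc1O | starting material
2 | chlorotriisopropylsilane | CC(C)[Si](Cl)(C(C)C)C(C)C | starting material
3 | 2,6‑dihydroxy‑4‑(triisopropylsilyloxy)benzaldehyde | O=Cc1c(O)cc(O[Si](C(C)C)(C(C)C)C(C)C)cc1O | intermediate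
4 | dimethylamine | CNC | starting material
5 | 2‑[(dimethylamino)methyl]‑5‑(triisopropylsilyloxy)benzene‑1,3‑diol | CN(C)Cc1c(O)cc(O[Si](C(C)C)(C(C)C)C(C)C)cc1O | intermediate
6 | isobutene (2‑methylpropene) | C=C(C)C | starting material
7 | 5‑hydroxy‑6‑methylidene‑3‑(triisopropylsilyloxy)cyclohexa‑2,4‑dien‑1‑one (o‑quinone methide) | C=C1C(=O)C=C(O[Si](C(C)C)(C(C)C)C(C)C)C=C1O | intermediate (not isolated)
8 | 2,2‑dimethyl‑7‑(triisopropylsilyloxy)chroman‑5‑ol | CC1(C)CCc2c(O)cc(O[Si](C(C)C)(C(C)C)C(C)C)cc2O1 | intermediate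
9 | 3‑chloro‑3‑methylbut‑1‑yne | C#CC(C)(C)Cl | starting material
10 | 2,2‑dimethyl‑5‑(2‑methylbut‑3‑yn‑2‑yloxy)‑7‑(triisopropylsilyloxy)chroman | CC1(C)CCc2c(OC(C)(C)C#C)cc(O[Si](C(C)C)(C(C)C)C(C)C)cc2O1 | intermediate
11 | 2,2‑dimethyl‑5‑(2‑methylbut‑3‑en‑2‑yloxy)‑7‑(triisopropylsilyloxy)chroman | CC1(C)CCc2c(OC(C)(C)C=C)cc(O[Si](C(C)C)(C(C)C)C(C)C)cc2O1 | intermediate
12 | 2,2‑dimethyl‑6‑(3‑methylbut‑2‑enyl)‑7‑(triisopropylsilyloxy)‑3,4‑dihydro‑2H‑chromen‑5(6H)‑one (ortho‑dienone, C6 unassigned) | CC(C)=CCC1C(=O)C2=C(C=C1O[Si](C(C)C)(C(C)C)C(C)C)OC(C)(C)CC2 | intermediate (not isolated)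
13 | 2,2‑dimethyl‑6‑(3‑methylbut‑2‑enyl)‑7‑(triisopropylsilyloxy)chroman‑5‑ol | CC(C)=CCc1c(O)c2CCC(C)(C)Oc2cc1O[Si](C(C)C)(C(C)C)C(C)C | intermediate
14 | N‑phenylbis(trifluoromethanesulfonimide) | O=S(=O)(N(c1ccccc1)S(=O)(=O)C(F)(F)F)C(F)(F)F | starting material
15 | 2,2‑dimethyl‑6‑(3‑methylbut‑2‑enyl)‑7‑(triisopropylsilyloxy)chroman‑5‑yl trifluoromethanesulfonate | CC(C)=CCc1c(OS(=O)(=O)C(F)(F)F)c2CCC(C)(C)Oc2cc1O[Si](C(C)C)(C(C)C)C(C)C | intermediate
16 | N‑iodosuccinimide | O=C1CCC(=O)N1I | starting material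
17 | 2,6‑dihydroxy‑3‑iodo‑4‑(triisopropylsilyloxy)benzaldehyde | O=Cc1c(O)cc(O[Si](C(C)C)(C(C)C)C(C)C)c(I)c1O | intermediate
18 | ethynyltrimethylsilane | C#C[Si](C)(C)C | starting material
19 | 2,6‑dihydroxy‑4‑(triisopropylsilyloxy)‑3‑[(trimethylsilyl)ethynyl]benzaldehyde | O=Cc1c(O)cc(O[Si](C(C)C)(C(C)C)C(C)C)c(C#C[Si](C)(C)C)c1O | intermediate (not isolated)
20 | 6‑hydroxy‑4‑(triisopropylsilyloxy)‑2‑(trimethylsilyl)benzofuran‑7‑carbaldehyde | O=Cc1c(O)cc(O[Si](C(C)C)(C(C)C)C(C)C)c2cc([Si](C)(C)C)oc12 | intermediate (not isolated)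
21 | 4,6‑dihydroxybenzofuran‑7‑carbaldehyde | O=Cc1c(O)cc(O)c2ccoc12 | intermediate
22 | triisopropylsilyl trifluoromethanesulfonate | CC(C)[Si](OS(=O)(=O)C(F)(F)F)(C(C)C)C(C)C | starting material
23 | 4,6‑bis(triisopropylsilyloxy)benzofuran‑7‑carbaldehyde | O=Cc1c(O[Si](C(C)C)(C(C)C)C(C)C)cc(O[Si](C(C)C)(C(C)C)C(C)C)c2ccoc12 | intermediate
24 | methyltriphenylphosphonium bromide | C[P+](c1ccccc1)(c1ccccc1)c1ccccc1.[Br-] | starting material
25 | 7‑ethenyl‑4,6‑bis(triisopropylsilyloxy)benzofuran | C=Cc1c(O[Si](C(C)C)(C(C)C)C(C)C)cc(O[Si](C(C)C)(C(C)C)C(C)C)c2ccoc12 | intermediate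
26 | pinacolborane | CC1(C)OBOC1(C)C | starting material
27 | 2‑[(1S)‑1‑[4,6‑bis(triisopropylsilyloxy)benzofuran‑7‑yl]ethyl]‑4,4,5,5‑tetramethyl‑1,3,2‑dioxaborolane | CC1(C)OB(OC1(C)C)[C@@H](C)c1c(O[Si](C(C)C)(C(C)C)C(C)C)cc(O[Si](C(C)C)(C(C)C)C(C)C)c2ccoc12 | intermediate
28 | 2‑bromopropene | C=C(C)Br | starting material
29 | lithium isopropenyl boronate complex of 27 (benzylic configuration as in 27) | [Li+].C=C(C)[B-]1(OC(C)(C)C(C)(C)O1)[C@@H](C)c1c(O[Si](C(C)C)(C(C)C)C(C)C)cc(O[Si](C(C)C)(C(C)C)C(C)C)c2ccoc12 | intermediate (not isolated)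
30 | 2‑[3‑[4,6‑bis(triisopropylsilyloxy)benzofuran‑7‑yl]‑1‑iodo‑2‑methylbutan‑2‑yl]‑4,4,5,5‑tetramethyl‑1,3,2‑dioxaborolane (benzylic configuration retained, quaternary centre as a mixture) | CC1(C)OB(OC1(C)C)C(C)(CI)[C@@H](C)c1c(O[Si](C(C)C)(C(C)C)C(C)C)cc(O[Si](C(C)C)(C(C)C)C(C)C)c2ccoc12 | intermediate (not isolated)
31 | 7‑[(2R)‑3‑methylbut‑3‑en‑2‑yl]‑4,6‑bis(triisopropylsilyloxy)benzofuran | C=C(C)[C@@H](C)c1c(O[Si](C(C)C)(C(C)C)C(C)C)cc(O[Si](C(C)C)(C(C)C)C(C)C)c2ccoc12 | intermediate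
32 | 2‑lithio derivative of 31 | C=C(C)[C@@H](C)c1c(O[Si](C(C)C)(C(C)C)C(C)C)cc(O[Si](C(C)C)(C(C)C)C(C)C)c2cc([Li])oc12 | intermediate (not isolated)
33 | 2‑(chlorozincio) derivative of 31 | C=C(C)[C@@H](C)c1c(O[Si](C(C)C)(C(C)C)C(C)C)cc(O[Si](C(C)C)(C(C)C)C(C)C)c2cc([Zn]Cl)oc12 | intermediate (not isolated)
34 | 2‑[2,2‑dimethyl‑6‑(3‑methylbut‑2‑enyl)‑7‑(triisopropylsilyloxy)chroman‑5‑yl]‑7‑[(2R)‑3‑methylbut‑3‑en‑2‑yl]‑4,6‑bis(triisopropylsilyloxy)benzofuran | C=C(C)[C@@H](C)c1c(O[Si](C(C)C)(C(C)C)C(C)C)cc(O[Si](C(C)C)(C(C)C)C(C)C)c2cc(-c3c(CC=C(C)C)c(O[Si](C(C)C)(C(C)C)C(C)C)cc4c3CCC(C)(C)O4)oc12 | intermediate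
35 | 2‑[7‑hydroxy‑2,2‑dimethyl‑6‑(3‑methylbut‑2‑enyl)chroman‑5‑yl]‑7‑[(2R)‑3‑methylbut‑3‑en‑2‑yl]benzofuran‑4,6‑diol | C=C(C)[C@@H](C)c1c(O)cc(O)c2cc(-c3c(CC=C(C)C)c(O)cc4c3CCC(C)(C)O4)oc12 | target

Total step count: 15. Longest linear sequence: 9 steps (1, 2–7, 14, 15 or 1, 8–13, 14, 15).

Steps most likely to fail

Step 3 (key step). The transient o‑quinone methide may be consumed by C‑alkylation of a second electron‑rich arene (oligomerisation) or by an ene reaction faster than it cycloadds to the unactivated gaseous alkene. The fallback sets out from 3 and returns at 8. It keeps the same [4+2] but generates a deactivated quinone methide anionically at low temperature. Boc2O/DMAP converts 3 into the bis(tert‑butyl carbonate) aldehyde F1. Borane–dimethyl sulfide reduces the formyl group to give the benzylic alcohol F2. t‑BuMgCl at −78 °C to rt under excess isobutene triggers alkoxide‑to‑carbonate acyl transfer and loss of tert‑butyl carbonate; the resulting Boc‑bearing quinone methide is more electrophilic, sits on a non‑nucleophilic ring, and is trapped by isobutene to give the 5‑O‑Boc chroman F3. Piperidine removes the carbonate to give 8.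

Step 12. Hydrocupration next to the bulky ortho‑silyloxy group may lose regiocontrol (linear boronate) and facial selectivity, eroding the enantiomeric purity carried through step 13. The fallback sets out from 23 and returns at 31, bypassing steps 11–13. Wittig olefination of 23 with ethyl 2‑(triphenylphosphoranylidene)propanoate gives the (E)‑enoate F4. DIBAL‑H reduces it to the (E)‑allylic alcohol F5. Diethyl chlorophosphate/pyridine gives the allylic phosphate F6. Copper‑catalysed enantioselective SN2′ allylic alkylation with MeMgBr (CuTC, chiral phosphoramidite, CH2Cl2, −78 °C) places the methyl group on the benzylic carbon and gives 31 directly, the ligand antipode being chosen for the (R) product.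

Step 14. Slow oxidative addition into the electron‑rich, di‑ortho‑substituted triflate may let the heteroarylzinc reagent decay by protonation or homocoupling before it couples. The fallback sets out from 15 (with 17 from step 8) and returns at 34. The furan ring is built at the union instead of being coupled as a preformed ring.
- Copper‑free Sonogashira coupling of 15 with ethynyltrimethylsilane (Pd/XPhos, Cs2CO3, MeCN, 80 °C; the stable alkyne tolerates forcing conditions) gives the silylalkyne F7.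
- K2CO3/MeOH at 0 °C gives the terminal alkyne F8.
- Sonogashira coupling of F8 with iodophenol 17 (Pd(PPh3)2Cl2, CuI, Et3N, DMF, 70 °C) gives the alkynylphenol F9, which is not isolated and cyclises through its 2‑OH to the 2‑arylbenzofuran aldehyde F10.
- TIPSOTf/2,6‑lutidine silylates the 6‑OH to give the tris‑silyl aldehyde F11.
- Wittig methylenation gives the vinylarene F12.
- Copper hydride hydroboration as in step 12 (the prenyl group is inert) gives the (S)‑boronate F13.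
- Zweifel olefination as in step 13 proceeds through the boronate complex F14 and the iodoalkyl boronate F15 to give 34.

Further compounds
F1 | step 3 | 2‑formyl‑5‑(triisopropylsilyloxy)‑1,3‑phenylene bis(tert‑butyl carbonate) | O=Cc1c(OC(=O)OC(C)(C)C)cc(O[Si](C(C)C)(C(C)C)C(C)C)cc1OC(=O)OC(C)(C)C
F2 | step 3 | 2‑(hydroxymethyl)‑5‑(triisopropylsilyloxy)‑1,3‑phenylene bis(tert‑butyl carbonate) | OCc1c(OC(=O)OC(C)(C)C)cc(O[Si](C(C)C)(C(C)C)C(C)C)cc1OC(=O)OC(C)(C)C
F3 | step 3 | tert‑butyl 2,2‑dimethyl‑7‑(triisopropylsilyloxy)chroman‑5‑yl carbonate | CC1(C)CCc2c(OC(=O)OC(C)(C)C)cc(O[Si](C(C)C)(C(C)C)C(C)C)cc2O1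
F4 | step 12 | ethyl (2E)‑3‑[4,6‑bis(triisopropylsilyloxy)benzofuran‑7‑yl]‑2‑methylprop‑2‑enoate | CCOC(=O)/C(C)=C/c1c(O[Si](C(C)C)(C(C)C)C(C)C)cc(O[Si](C(C)C)(C(C)C)C(C)C)c2ccoc12
F5 | step 12 | (2E)‑3‑[4,6‑bis(triisopropylsilyloxy)benzofuran‑7‑yl]‑2‑methylprop‑2‑en‑1‑ol | OC/C(C)=C/c1c(O[Si](C(C)C)(C(C)C)C(C)C)cc(O[Si](C(C)C)(C(C)C)C(C)C)c2ccoc12
F6 | step 12 | diethyl (2E)‑3‑[4,6‑bis(triisopropylsilyloxy)benzofuran‑7‑yl]‑2‑methylprop‑2‑en‑1‑yl phosphate | CCOP(=O)(OCC)OC/C(C)=C/c1c(O[Si](C(C)C)(C(C)C)C(C)C)cc(O[Si](C(C)C)(C(C)C)C(C)C)c2ccoc12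
F7 | step 14 | 2,2‑dimethyl‑6‑(3‑methylbut‑2‑enyl)‑7‑(triisopropylsilyloxy)‑5‑[(trimethylsilyl)ethynyl]chroman | CC(C)=CCc1c(C#C[Si](C)(C)C)c2CCC(C)(C)Oc2cc1O[Si](C(C)C)(C(C)C)C(C)C
F8 | step 14 | 5‑ethynyl‑2,2‑dimethyl‑6‑(3‑methylbut‑2‑enyl)‑7‑(triisopropylsilyloxy)chroman | C#Cc1c(CC=C(C)C)c(O[Si](C(C)C)(C(C)C)C(C)C)cc2OC(C)(C)CCc12
F9 | step 14 | 3‑{[2,2‑dimethyl‑6‑(3‑methylbut‑2‑enyl)‑7‑(triisopropylsilyloxy)chroman‑5‑yl]ethynyl}‑2,6‑dihydroxy‑4‑(triisopropylsilyloxy)benzaldehyde (not isolated) | O=Cc1c(O)cc(O[Si](C(C)C)(C(C)C)C(C)C)c(C#Cc2c(CC=C(C)C)c(O[Si](C(C)C)(C(C)C)C(C)C)cc3OC(C)(C)CCc23)c1O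
F10 | step 14 | 2‑[2,2‑dimethyl‑6‑(3‑methylbut‑2‑enyl)‑7‑(triisopropylsilyloxy)chroman‑5‑yl]‑6‑hydroxy‑4‑(triisopropylsilyloxy)benzofuran‑7‑carbaldehyde | O=Cc1c(O)cc(O[Si](C(C)C)(C(C)C)C(C)C)c2cc(-c3c(CC=C(C)C)c(O[Si](C(C)C)(C(C)C)C(C)C)cc4c3CCC(C)(C)O4)oc12
F11 | step 14 | 2‑[2,2‑dimethyl‑6‑(3‑methylbut‑2‑enyl)‑7‑(triisopropylsilyloxy)chroman‑5‑yl]‑4,6‑bis(triisopropylsilyloxy)benzofuran‑7‑carbaldehyde | O=Cc1c(O[Si](C(C)C)(C(C)C)C(C)C)cc(O[Si](C(C)C)(C(C)C)C(C)C)c2cc(-c3c(CC=C(C)C)c(O[Si](C(C)C)(C(C)C)C(C)C)cc4c3CCC(C)(C)O4)oc12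
F12 | step 14 | 2‑[2,2‑dimethyl‑6‑(3‑methylbut‑2‑enyl)‑7‑(triisopropylsilyloxy)chroman‑5‑yl]‑7‑ethenyl‑4,6‑bis(triisopropylsilyloxy)benzofuran | C=Cc1c(O[Si](C(C)C)(C(C)C)C(C)C)cc(O[Si](C(C)C)(C(C)C)C(C)C)c2cc(-c3c(CC=C(C)C)c(O[Si](C(C)C)(C(C)C)C(C)C)cc4c3CCC(C)(C)O4)oc12
F13 | step 14 | (S)‑configured 1‑(benzofuran‑7‑yl)ethyl pinacol boronate of the coupled skeleton | CC1(C)OB(OC1(C)C)[C@@H](C)c1c(O[Si](C(C)C)(C(C)C)C(C)C)cc(O[Si](C(C)C)(C(C)C)C(C)C)c2cc(-c3c(CC=C(C)C)c(O[Si](C(C)C)(C(C)C)C(C)C)cc4c3CCC(C)(C)O4)oc12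
F14 | step 14 | lithium isopropenyl boronate complex of F13 (not isolated) | [Li+].C=C(C)[B-]1(OC(C)(C)C(C)(C)O1)[C@@H](C)c1c(O[Si](C(C)C)(C(C)C)C(C)C)cc(O[Si](C(C)C)(C(C)C)C(C)C)c2cc(-c3c(CC=C(C)C)c(O[Si](C(C)C)(C(C)C)C(C)C)cc4c3CCC(C)(C)O4)oc12
F15 | step 14 | iodoalkyl boronate from F14 (not isolated; benzylic configuration retained, quaternary centre as a mixture) | CC1(C)OB(OC1(C)C)C(C)(CI)[C@@H](C)c1c(O[Si](C(C)C)(C(C)C)C(C)C)cc(O[Si](C(C)C)(C(C)C)C(C)C)c2cc(-c3c(CC=C(C)C)c(O[Si](C(C)C)(C(C)C)C(C)C)cc4c3CCC(C)(C)O4)oc12
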